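**Retrosynthetic overview**

1. The two 4-hydroxybenzoate esters are cut last, giving diol 23 and a silyl-protected 4-hydroxybenzoic acid (Mitsunobu). The C5 propenol chain is cut next, giving aryl bromide 21 and a hydroxypropenyl boronate (Suzuki).
2. The strategy rests on C2: it is benzylic and para to the free OH of the 4-hydroxy-3,5-dimethoxyphenyl ring, and it carries O1 of the dihydrofuran ring. Breaking O1–C2 gives diphenol 19, in which C2 is a CH2 group lying next to the C7a phenol, with C3 and its CH2OH arm already in place. Oxidation of the syringyl phenol makes C2 the electrophilic end of a para-quinone methide; the dihydrofuran ring is the only ring built, and both benzene rings are bought.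
3. C3 is set by Evans benzylation of the arylacetyl imide 11 with the syringyl bromide 15, followed by LiBH4 cleavage and MOM removal.
4. Imide 11 comes from 4-bromo-2-methoxyphenol by O-allylation, Claisen rearrangement and oxidative cleavage of the allyl group. The C5 bromine is kept on purpose: it makes that phenol ring harder to oxidise in the ring closure and is the handle for the side chain afterwards.

Key step: step 13

Assumption: (E)-3-hydroxyprop-1-enylboronic acid pinacol ester (22) and (R)-4-benzyl-2-oxazolidinone (9) are taken as purchased reagents.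

**Route**

Step 1
Reactants: 1 4-bromo-2-methoxyphenol; 2 allyl bromide
Product: 3 1-(allyloxy)-4-bromo-2-methoxybenzene
Conditions: K2CO3, acetone, reflux
Reagents that add atoms: none
Why: Williamson O-allylation of the phenoxide with a reactive primary allylic bromide (SN2) should be clean.

Step 2
Reactants: 3 1-(allyloxy)-4-bromo-2-methoxybenzene
Product: 4 2-allyl-4-bromo-6-methoxyphenol
Conditions: N,N-diethylaniline, 200 °C, sealed tube
Reagents that add atoms: none
Why: Aromatic Claisen [3,3]-rearrangement can only deliver the allyl group to the one free ortho carbon, since the other ortho position carries the methoxy group, and tautomerisation restores the phenol.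

Step 3
Reactants: 4 2-allyl-4-bromo-6-methoxyphenol
Product: 5 1-allyl-5-bromo-3-methoxy-2-(methoxymethoxy)benzene
Conditions: NaH, MOMCl, DMF, 0 °C to rt
Reagents that add atoms: chloromethyl methyl ether, COCCl
Why: Alkylation of the sodium phenoxide with MOMCl gives an acetal that should survive the oxidative, basic and hydride steps ahead and leave with acid together with the second MOM group.

Step 4
Reactants: 5 1-allyl-5-bromo-3-methoxy-2-(methoxymethoxy)benzene
Product: 7 2-[5-bromo-3-methoxy-2-(methoxymethoxy)phenyl]acetaldehyde, via 3-arylpropane-1,2-diol 6 (not isolated)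
Conditions: OsO4 (cat.), NaIO4, 2,6-lutidine, dioxane/H2O, rt
Reagents that add atoms: sodium periodate, [Na+].[O-]I(=O)(=O)=O; water, O (oxygen atoms of diol 6 and of the aldehyde, relayed by catalytic OsO4)
Why: Lemieux–Johnson oxidation (catalytic dihydroxylation of the terminal alkene, then periodate glycol cleavage) should leave the arene, the aryl bromide and the MOM acetal untouched, and the lutidine buffer suppresses over-oxidation.

Step 5
Reactants: 7 2-[5-bromo-3-methoxy-2-(methoxymethoxy)phenyl]acetaldehyde
Product: 8 2-[5-bromo-3-methoxy-2-(methoxymethoxy)phenyl]acetic acid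
Conditions: NaClO2, NaH2PO4, 2-methyl-2-butene, t-BuOH/H2O, 0 °C to rt
Reagents that add atoms: sodium chlorite, [Na+].[O-]Cl=O
Why: Pinnick oxidation converts the crude aldehyde to the acid at about pH 4, where the MOM acetal is stable, and the alkene scavenger keeps hypochlorous acid away from the electron-rich ring.

Step 6
Reactants: 8 2-[5-bromo-3-methoxy-2-(methoxymethoxy)phenyl]acetic acid; 9 (R)-4-benzyl-2-oxazolidinone
Product: 11 (R)-4-benzyl-3-{2-[5-bromo-3-methoxy-2-(methoxymethoxy)phenyl]acetyl}oxazolidin-2-one, via mixed pivalic anhydride 10 (not isolated)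
Conditions: PivCl, Et3N, THF, –20 °C; then 9, LiCl, –20 °C to rt
Reagents that add atoms: pivaloyl chloride, CC(C)(C)C(=O)Cl (its atoms are carried by intermediate 10 only)
Why: N-acylation of the oxazolidinone through the mixed pivalic anhydride under LiCl/Et3N is non-acidic, so the MOM ether ortho to the acetic acid chain should not be lost to lactonisation.

Step 7
Reactants: 12 syringaldehyde
Product: 13 3,5-dimethoxy-4-(methoxymethoxy)benzaldehyde
Conditions: MOMCl, K2CO3, acetone, 0 °C to rt
Reagents that add atoms: chloromethyl methyl ether, COCCl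
Why: The acidic para-formyl phenol is deprotonated by carbonate and O-alkylated by MOMCl despite its two ortho methoxy groups.

Step 8
Reactants: 13 3,5-dimethoxy-4-(methoxymethoxy)benzaldehyde
Product: 14 [3,5-dimethoxy-4-(methoxymethoxy)phenyl]methanol
Conditions: NaBH4, MeOH, 0 °C
Reagents that add atoms: none
Why: Borohydride reduction of an aryl aldehyde to the benzylic alcohol is chemoselective, and the acetal is inert.

Step 9
Reactants: 14 [3,5-dimethoxy-4-(methoxymethoxy)phenyl]methanol
Product: 15 5-(bromomethyl)-1,3-dimethoxy-2-(methoxymethoxy)benzene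
Conditions: CBr4, PPh3, CH2Cl2, 0 °C; used at once
Reagents that add atoms: carbon tetrabromide, BrC(Br)(Br)Br
Why: Appel bromination works under neutral conditions, so no HBr is present to cleave the MOM acetal of this electron-rich benzylic bromide.

Step 10
Reactants: 11 (R)-4-benzyl-3-{2-[5-bromo-3-methoxy-2-(methoxymethoxy)phenyl]acetyl}oxazolidin-2-one; 15 5-(bromomethyl)-1,3-dimethoxy-2-(methoxymethoxy)benzene
Product: 17 (R)-4-benzyl-3-{(2R)-2-[5-bromo-3-methoxy-2-(methoxymethoxy)phenyl]-3-[3,5-dimethoxy-4-(methoxymethoxy)phenyl]propanoyl}oxazolidin-2-one, via sodium Z-enolate 16 (not isolated)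
Conditions: NaHMDS, THF, –78 °C; then 15, –78 to –40 °C; AcOH quench at low temperature
Reagents that add atoms: sodium bis(trimethylsilyl)amide, C[Si](C)(C)N([Na])[Si](C)(C)C (only the sodium of intermediate 16)
Why: Evans alkylation of the chelated Z-enolate, in which the benzyl group of the (R)-auxiliary blocks one face, so the benzylic bromide enters from the other face and sets the (R) centre that becomes C3; the cold acidic quench limits epimerisation of the acidic α-aryl C–H.

Step 11
Reactants: 17 the alkylated imide
Product: 18 (R)-2-[5-bromo-3-methoxy-2-(methoxymethoxy)phenyl]-3-[3,5-dimethoxy-4-(methoxymethoxy)phenyl]propan-1-ol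
Conditions: LiBH4, MeOH (1 equiv), THF/Et2O, 0 °C
Reagents that add atoms: none
Why: Reductive cleavage of the N-acyl oxazolidinone with LiBH4 gives the primary alcohol without touching the stereocentre, the aryl bromide or the acetals, and returns the auxiliary.

Step 12
Reactants: 18 the bis-MOM alcohol
Product: 19 (R)-2-(5-bromo-2-hydroxy-3-methoxyphenyl)-3-(4-hydroxy-3,5-dimethoxyphenyl)propan-1-ol
Conditions: HCl (cat.), MeOH, 40 °C
Reagents that add atoms: none
Why: Acid-catalysed acetal methanolysis frees both phenols, and the molecule holds no other acid-labile group and no ionisable benzylic oxygen at this stage.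

Step 13
Reactants: 19 (R)-2-(5-bromo-2-hydroxy-3-methoxyphenyl)-3-(4-hydroxy-3,5-dimethoxyphenyl)propan-1-ol
Product: 21 [(2S,3R)-5-bromo-2-(4-hydroxy-3,5-dimethoxyphenyl)-7-methoxy-2,3-dihydrobenzofuran-3-yl]methanol, via para-quinone methide 20 (not isolated)
Conditions: graphite anode, Pt cathode, undivided cell, constant current (low current density, 2.0 F/mol), Bu4NBF4, CH2Cl2/HFIP (4:1), dilute, 0 °C
Reagents that add atoms: none
Why: Anodic loss of two electrons and two protons from the 4-alkyl-2,6-dimethoxyphenol (phenoxyl radical, phenoxonium ion, then loss of a benzylic C2 proton) should give para-quinone methide 20, and the ortho-phenol of the bromo ring then adds to its exocyclic carbon in an oxa-1,6-addition that restores the aromatic ring. The closest known reaction type is the oxidative (anodic, DDQ or Ag2O) formation of para-quinone methides from 4-alkyl-2,6-dimethoxyphenols with capture by oxygen nucleophiles, and the closure itself is the way 8–5′-coupled quinone methides become phenylcoumarans. The dihydrofuran ring closes by 5-exo-trig attack of the C7a oxygen on C2, which forms O1–C2. The new C2 centre is controlled by the C3 centre: the aryl group takes the face opposite to the CH2OH arm, and because the addition is reversible through the quinone methide the trans isomer is also the thermodynamic one, giving (2S,3R). The step needs oxidation of the syringyl phenol alone, which its lower oxidation potential should secure (two methoxy donors and a para alkyl group, against one methoxy group and a para bromine on the other ring, which could only form an ortho-quinone methide by losing the C3 hydrogen); the charge is limited to 2 F/mol to spare the product, and the non-nucleophilic medium leaves the tethered phenol as the only good nucleophile.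

Step 14
Reactants: 21 the bromo dihydrobenzofuran; 22 (E)-3-(4,4,5,5-tetramethyl-1,3,2-dioxaborolan-2-yl)prop-2-en-1-ol
Product: 23 (E)-3-[(2S,3R)-2-(4-hydroxy-3,5-dimethoxyphenyl)-3-(hydroxymethyl)-7-methoxy-2,3-dihydrobenzofuran-5-yl]prop-2-en-1-ol
Conditions: XPhos Pd G3 (cat.), K3PO4, THF/H2O, 45 °C
Reagents that add atoms: none
Why: Suzuki–Miyaura coupling of the alkenyl boronate keeps the E geometry, and the bulky biarylphosphine catalyst lets the electron-rich bromide react at a temperature and basicity mild enough not to open the 4-hydroxybenzyl aryl ether.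

Step 15
Reactants: 24 4-hydroxybenzoic acid
Product: 26 4-(tert-butyldimethylsilyloxy)benzoic acid, via bis-silylated acid 25 (not isolated)
Conditions: TBSCl (2.2 equiv), imidazole, DMF, rt; then AcOH/THF/H2O, rt
Reagents that add atoms: tert-butyldimethylsilyl chloride, CC(C)(C)[Si](C)(C)Cl
Why: Both acidic OH groups are silylated, and aqueous acetic acid then hydrolyses the labile silyl ester while the aryl silyl ether stays.

Step 16
Reactants: 23 the diol; 26 4-(tert-butyldimethylsilyloxy)benzoic acid
Product: 27 [(2S,3R)-2-(4-hydroxy-3,5-dimethoxyphenyl)-7-methoxy-5-{(E)-3-[4-(tert-butyldimethylsilyloxy)benzoyloxy]prop-1-enyl}-2,3-dihydrobenzofuran-3-yl]methyl 4-(tert-butyldimethylsilyloxy)benzoate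
Conditions: 26 (2.4 equiv), PPh3, DIAD (added last), THF, 0 °C to rt
Reagents that add atoms: none
Why: Mitsunobu esterification activates both primary alcohols as alkoxyphosphonium ions for SN2 displacement by the carboxylate, which as the far stronger acid should outcompete the hindered 2,6-dimethoxyphenol as nucleophile, and no stereocentre or alkene geometry is involved.

Step 17
Reactants: 27 the bis-silyl diester
Product: 28 quiquesetinerviusin B, [(2S,3R)-2-(4-hydroxy-3,5-dimethoxyphenyl)-5-[(E)-3-(4-hydroxybenzoyloxy)prop-1-enyl]-7-methoxy-2,3-dihydrobenzofuran-3-yl]methyl 4-hydroxybenzoate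
Conditions: TBAF, AcOH, THF, 0 °C
Reagents that add atoms: none
Why: Fluoride cleaves the two aryl silyl ethers, and the acetic acid buffer keeps the medium from becoming basic enough to attack the benzoate esters or open the phenylcoumaran.

**Compound list**

1 | 4-bromo-2-methoxyphenol | COc1cc(Br)ccc1O | starting material
2 | allyl bromide | C=CCBr | starting material
3 | 1-(allyloxy)-4-bromo-2-methoxybenzene | COc1cc(Br)ccc1OCC=C | intermediate
4 | 2-allyl-4-bromo-6-methoxyphenol | COc1cc(Br)cc(CC=C)c1O | intermediate
5 | 1-allyl-5-bromo-3-methoxy-2-(methoxymethoxy)benzene | COCOc1c(CC=C)cc(Br)cc1OC | intermediate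
6 | 3-[5-bromo-3-methoxy-2-(methoxymethoxy)phenyl]propane-1,2-diol (racemic, not isolated) | COCOc1c(CC(O)CO)cc(Br)cc1OC | intermediate
7 | 2-[5-bromo-3-methoxy-2-(methoxymethoxy)phenyl]acetaldehyde | COCOc1c(CC=O)cc(Br)cc1OC | intermediate
8 | 2-[5-bromo-3-methoxy-2-(methoxymethoxy)phenyl]acetic acid | COCOc1c(CC(=O)O)cc(Br)cc1OC | intermediate
9 | (R)-4-benzyl-2-oxazolidinone | O=C1N[C@H](Cc2ccccc2)CO1 | starting material
10 | 2-[5-bromo-3-methoxy-2-(methoxymethoxy)phenyl]acetic pivalic anhydride (not isolated) | COCOc1c(CC(=O)OC(=O)C(C)(C)C)cc(Br)cc1OC | intermediate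
11 | (R)-4-benzyl-3-{2-[5-bromo-3-methoxy-2-(methoxymethoxy)phenyl]acetyl}oxazolidin-2-one | COCOc1c(CC(=O)N2[C@H](Cc3ccccc3)COC2=O)cc(Br)cc1OC | intermediate
12 | syringaldehyde | COc1cc(C=O)cc(OC)c1O | starting material
13 | 3,5-dimethoxy-4-(methoxymethoxy)benzaldehyde | COCOc1c(OC)cc(C=O)cc1OC | intermediate
14 | [3,5-dimethoxy-4-(methoxymethoxy)phenyl]methanol | COCOc1c(OC)cc(CO)cc1OC | intermediate
15 | 5-(bromomethyl)-1,3-dimethoxy-2-(methoxymethoxy)benzene | COCOc1c(OC)cc(CBr)cc1OC | intermediate
16 | sodium (Z)-enolate of imide 11 (not isolated) | [Na+].[O-]/C(=C\c1cc(Br)cc(OC)c1OCOC)N1[C@H](Cc2ccccc2)COC1=O | intermediate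
17 | (R)-4-benzyl-3-{(2R)-2-[5-bromo-3-methoxy-2-(methoxymethoxy)phenyl]-3-[3,5-dimethoxy-4-(methoxymethoxy)phenyl]propanoyl}oxazolidin-2-one | COCOc1c(OC)cc(C[C@@H](C(=O)N2[C@H](Cc3ccccc3)COC2=O)c2cc(Br)cc(OC)c2OCOC)cc1OC | intermediate
18 | (R)-2-[5-bromo-3-methoxy-2-(methoxymethoxy)phenyl]-3-[3,5-dimethoxy-4-(methoxymethoxy)phenyl]propan-1-ol | COCOc1c(OC)cc(C[C@@H](CO)c2cc(Br)cc(OC)c2OCOC)cc1OC | intermediate
19 | (R)-2-(5-bromo-2-hydroxy-3-methoxyphenyl)-3-(4-hydroxy-3,5-dimethoxyphenyl)propan-1-ol | COc1cc(C[C@@H](CO)c2cc(Br)cc(OC)c2O)cc(OC)c1O | intermediate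
20 | 4-[(2R)-2-(5-bromo-2-hydroxy-3-methoxyphenyl)-3-hydroxypropylidene]-2,6-dimethoxycyclohexa-2,5-dien-1-one (not isolated) | COC1=CC(=C[C@@H](CO)c2cc(Br)cc(OC)c2O)C=C(OC)C1=O | intermediate
21 | [(2S,3R)-5-bromo-2-(4-hydroxy-3,5-dimethoxyphenyl)-7-methoxy-2,3-dihydrobenzofuran-3-yl]methanol | COc1cc([C@H]2Oc3c(OC)cc(Br)cc3[C@@H]2CO)cc(OC)c1O | intermediate
22 | (E)-3-(4,4,5,5-tetramethyl-1,3,2-dioxaborolan-2-yl)prop-2-en-1-ol | OC/C=C/B1OC(C)(C)C(C)(C)O1 | starting material
23 | (E)-3-[(2S,3R)-2-(4-hydroxy-3,5-dimethoxyphenyl)-3-(hydroxymethyl)-7-methoxy-2,3-dihydrobenzofuran-5-yl]prop-2-en-1-ol | COc1cc([C@H]2Oc3c(OC)cc(/C=C/CO)cc3[C@@H]2CO)cc(OC)c1O | intermediate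
24 | 4-hydroxybenzoic acid | O=C(O)c1ccc(O)cc1 | starting material
25 | tert-butyldimethylsilyl 4-(tert-butyldimethylsilyloxy)benzoate (not isolated) | CC(C)(C)[Si](C)(C)OC(=O)c1ccc(O[Si](C)(C)C(C)(C)C)cc1 | intermediate
26 | 4-(tert-butyldimethylsilyloxy)benzoic acid | CC(C)(C)[Si](C)(C)Oc1ccc(C(=O)O)cc1 | intermediate
27 | bis-TBS ether of the target at both 4-hydroxybenzoate groups, (2S,3R) | COc1cc([C@H]2Oc3c(OC)cc(/C=C/COC(=O)c4ccc(O[Si](C)(C)C(C)(C)C)cc4)cc3[C@@H]2COC(=O)c2ccc(O[Si](C)(C)C(C)(C)C)cc2)cc(OC)c1O | intermediate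
28 | quiquesetinerviusin B | COc1cc([C@H]2Oc3c(OC)cc(/C=C/COC(=O)c4ccc(O)cc4)cc3[C@@H]2COC(=O)c2ccc(O)cc2)cc(OC)c1O | target

**Step count and risks**

Total: 17 steps. Longest linear sequence: 13 steps (steps 1–6, 10–14, 16, 17, from 4-bromo-2-methoxyphenol).

Step 13 (key step). Three processes may interfere. The product keeps a syringyl phenol that is oxidised at nearly the same potential as that of 19, and its further oxidation with loss of the C2 hydrogen leads towards a benzofuran. Quinone methide 20 may tautomerise to a stilbene, which erases the C3 centre. The bromo phenol may be oxidised unselectively at high conversion. The fallback replaces oxidation by ionisation and sets out from acid 8. Acid 8 is coupled through its mixed pivalic anhydride with (S)-4-benzyl-2-oxazolidinone to give (S)-4-benzyl-3-{2-[5-bromo-3-methoxy-2-(methoxymethoxy)phenyl]acetyl}oxazolidin-2-one F1. The enantiomeric auxiliary is needed because the boron aldol reaction uses the enolate face opposite to the one used in alkylation. Enolisation with Bu2BOTf/iPr2NEt and addition to aldehyde 13 should give the Evans syn-aldol adduct F2, and LiBH4 should cleave it to the 1,3-diol F3. HCl in MeOH should then remove both MOM groups and ionise the benzylic alcohol para to the freed phenol; the ortho-phenol captures the resulting quinone methide or benzylic cation to give the trans-dihydrobenzofuran 21, where the fallback rejoins the route.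

Step 10. The stabilised arylacetyl enolate may alkylate slowly, the acidic α-aryl centre of the product may epimerise under the basic conditions, and the electron-rich benzylic bromide may decompose before it reacts. The fallback sets out from acid 8 and aldehyde 13. Perkin condensation (Ac2O, Et3N, 110 °C) should give the (E)-2,3-diarylacrylic acid F4. Asymmetric hydrogenation with a chiral iridium spiro phosphine–oxazoline catalyst (H2, Et3N, MeOH), using the ligand enantiomer that delivers the (R)-acid, should give the (R)-2,3-diarylpropanoic acid F5. BH3·SMe2 should reduce F5 to alcohol 18, where the fallback rejoins the route.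

Step 16. The free syringyl phenol may be O-alkylated by an activated alcohol, the electron-rich cinnamyl oxyphosphonium ion may ionise or undergo allylic transposition, and the double esterification may stop halfway. The fallback sets out from diol 23 and switches from alcohol activation to acyl activation with the phenol masked. TBSCl (excess) and imidazole should give the tris-silyl ether F6. PPTS in MeOH should cleave the two alkyl silyl ethers but not the hindered aryl silyl ether, giving the phenol-protected diol F7. Steglich esterification of both alcohols with acid 26 (EDC, DMAP, CH2Cl2) should give the tris-silyl diester F8. TBAF/AcOH should remove the three aryl silyl groups and give target 28, where the fallback ends.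

**Further compounds**

F1 | step 13 | (S)-4-benzyl-3-{2-[5-bromo-3-methoxy-2-(methoxymethoxy)phenyl]acetyl}oxazolidin-2-one | COCOc1c(CC(=O)N2[C@@H](Cc3ccccc3)COC2=O)cc(Br)cc1OC
F2 | step 13 | (S)-4-benzyl-3-{(2S,3S)-2-[5-bromo-3-methoxy-2-(methoxymethoxy)phenyl]-3-[3,5-dimethoxy-4-(methoxymethoxy)phenyl]-3-hydroxypropanoyl}oxazolidin-2-one | COCOc1c(OC)cc([C@@H](O)[C@@H](C(=O)N2[C@@H](Cc3ccccc3)COC2=O)c2cc(Br)cc(OC)c2OCOC)cc1OC
F3 | step 13 | (1S,2R)-2-[5-bromo-3-methoxy-2-(methoxymethoxy)phenyl]-1-[3,5-dimethoxy-4-(methoxymethoxy)phenyl]propane-1,3-diol | COCOc1c(OC)cc([C@@H](O)[C@@H](CO)c2cc(Br)cc(OC)c2OCOC)cc1OC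
F4 | step 10 | (E)-2-[5-bromo-3-methoxy-2-(methoxymethoxy)phenyl]-3-[3,5-dimethoxy-4-(methoxymethoxy)phenyl]acrylic acid | COCOc1c(OC)cc(/C=C(/C(=O)O)c2cc(Br)cc(OC)c2OCOC)cc1OC
F5 | step 10 | (R)-2-[5-bromo-3-methoxy-2-(methoxymethoxy)phenyl]-3-[3,5-dimethoxy-4-(methoxymethoxy)phenyl]propanoic acid | COCOc1c(OC)cc(C[C@@H](C(=O)O)c2cc(Br)cc(OC)c2OCOC)cc1OC
F6 | step 16 | tris(tert-butyldimethylsilyl) ether of diol 23 (both alcohols and the phenol silylated), (2S,3R) | COc1cc([C@H]2Oc3c(OC)cc(/C=C/CO[Si](C)(C)C(C)(C)C)cc3[C@@H]2CO[Si](C)(C)C(C)(C)C)cc(OC)c1O[Si](C)(C)C(C)(C)C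
F7 | step 16 | (E)-3-[(2S,3R)-2-[4-(tert-butyldimethylsilyloxy)-3,5-dimethoxyphenyl]-3-(hydroxymethyl)-7-methoxy-2,3-dihydrobenzofuran-5-yl]prop-2-en-1-ol | COc1cc([C@H]2Oc3c(OC)cc(/C=C/CO)cc3[C@@H]2CO)cc(OC)c1O[Si](C)(C)C(C)(C)C
F8 | step 16 | tris-TBS ether of the target (syringyl phenol and both 4-hydroxybenzoate phenols silylated), (2S,3R) | COc1cc([C@H]2Oc3c(OC)cc(/C=C/COC(=O)c4ccc(O[Si](C)(C)C(C)(C)C)cc4)cc3[C@@H]2COC(=O)c2ccc(O[Si](C)(C)C(C)(C)C)cc2)cc(OC)c1O[Si](C)(C)C(C)(C)C
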